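**Plan**

1. Numbering used here: C1 ring ketone, C2 (N-bearing), C3 (=CH), C4 (carbinol), C5/C6 (epoxide), C7 onward for the triene. Retrosynthetic cuts, in order: C8–C9 (Stille), C7=C8 (chromium olefination of a C4 aldehyde), the epoxide C–O bonds, then the ring bonds C2=C3 and C4–C5 together.
2. Enabling feature: in the cyclohexenone, C5 is β and C2 is α to the C1 carbonyl, and C3–C4 is a hidden α-oxy aldehyde. An ethynyl ketone C5≡C6–C1(=O)–C2H2–NHCOR (from glycine) and the enamine of a protected glyceraldehyde (C3, C4, C7) should therefore give the whole 2-amido-p-quinol dienone by Michael addition then aldol condensation in one operation.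
3. Forward order: ynone 8 and diacetal aldehyde 13 are made separately; the annulation builds the only carbocycle formed in the route; then diacetal removal, hydroxyl-directed epoxidation, unmasking of the C4 aldehyde, (E)-vinylstannane formation and a final Stille union with the bromodienamide.
4. Stereochemistry: C4 comes from (S)-glycerate, relayed through the two acetal centres of a butane-2,3-diacetal while C4 itself is flattened (self-regeneration of the stereocentre). C5 and C6 follow from epoxidation directed by the C4 hydroxyl. Alkene geometry comes from HWE, Hodgson–Takai olefination and stereoretentive Stille coupling.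

Key step: step 7

Assumption: read with the numbering above, the given SMILES is (4R,5S,6R) with the 4-hydroxyl cis to the epoxide oxygen; all descriptors below follow from it, and they change letter at C4 only where substituent priorities change.

**Route**

Step 1
Reactants: 1 cyclohexanecarbaldehyde; 2 triethyl 4-phosphonocrotonate
Product: 3 ethyl (2E,4E)-5-cyclohexylpenta-2,4-dienoate
Conditions: LiHMDS, THF, −78 °C → 0 °C
Reagents that add atoms: none
Why: Vinylogous Horner–Wadsworth–Emmons olefination of a saturated aldehyde with the γ-phosphonate anion should give the (2E,4E)-dienoate, the new alkene being E by the usual thermodynamic control.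

Step 2
Reactants: 3 ethyl (2E,4E)-5-cyclohexylpenta-2,4-dienoate
Product: 4 (2E,4E)-5-cyclohexylpenta-2,4-dienoic acid
Conditions: LiOH, THF/MeOH/H2O, rt; then 1 M HCl
Reagents that add atoms: lithium hydroxide, [Li+].[OH-]
Why: Saponification of the ethyl ester under mild hydroxide conditions should leave the diene geometry untouched and give the acid on acidification.

Step 3
Reactants: 4 (2E,4E)-5-cyclohexylpenta-2,4-dienoic acid; 5 2-amino-N-methoxy-N-methylacetamide hydrochloride
Product: 6 (2E,4E)-5-cyclohexyl-N-{2-[methoxy(methyl)amino]-2-oxoethyl}penta-2,4-dienamide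
Conditions: EDC·HCl, HOBt, iPr2NEt, CH2Cl2, 0 °C → rt
Reagents that add atoms: none
Why: Carbodiimide/HOBt amide coupling of the acid with the glycine Weinreb amide is a standard acylation with no stereochemical issue.

Step 4
Reactants: 6 (2E,4E)-5-cyclohexyl-N-{2-[methoxy(methyl)amino]-2-oxoethyl}penta-2,4-dienamide; 7 ethynylmagnesium bromide
Product: 8 (2E,4E)-5-cyclohexyl-N-(2-oxobut-3-yn-1-yl)penta-2,4-dienamide
Conditions: 7 (3.5 equiv), THF, −78 °C → 0 °C; inverse quench into cold aq NaHSO4
Reagents that add atoms: none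
Why: Weinreb ketone synthesis, in which the first equivalent deprotonates the amide N–H (shielding the dienamide), the second adds once to the N-methoxy-N-methylamide, and the chelated tetrahedral intermediate survives until the acidic inverse quench, which also keeps the released N,O-dimethylhydroxylamine protonated so that it cannot add to the ynone.

Step 5
Reactants: 9 methyl (4S)-2,2-dimethyl-1,3-dioxolane-4-carboxylate; 10 butane-2,3-dione; 11 trimethyl orthoformate
Product: 12 methyl (2S,5S,6S)-5,6-dimethoxy-5,6-dimethyl-1,4-dioxane-2-carboxylate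
Conditions: CSA (cat.), MeOH, reflux
Reagents that add atoms: none
Why: Acid-catalysed transacetalisation to the butane-2,3-diacetal under thermodynamic control should place both methoxy groups axial (anomeric effect) and the ester equatorial, so the (S)-glycerate centre fixes the two new acetal centres as 5S,6S.

Step 6
Reactants: 12 methyl (2S,5S,6S)-5,6-dimethoxy-5,6-dimethyl-1,4-dioxane-2-carboxylate
Product: 13 (2S,5S,6S)-5,6-dimethoxy-5,6-dimethyl-1,4-dioxane-2-carbaldehyde
Conditions: DIBAL-H, CH2Cl2, −78 °C; Rochelle salt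
Reagents that add atoms: none
Why: Low-temperature DIBAL-H reduction of the α-alkoxy ester stops at the hemiacetal aluminate and gives the aldehyde on work-up, the acetal centres being untouched and any epimerisation at C2 being harmless because that centre is flattened in step 7.

Step 7
Reactants: 13 (2S,5S,6S)-5,6-dimethoxy-5,6-dimethyl-1,4-dioxane-2-carbaldehyde; 8 (2E,4E)-5-cyclohexyl-N-(2-oxobut-3-yn-1-yl)penta-2,4-dienamide
Product: 16 (2E,4E)-5-cyclohexyl-N-[(2S,3S,6S)-2,3-dimethoxy-2,3-dimethyl-9-oxo-1,4-dioxaspiro[5.5]undeca-7,10-dien-8-yl]penta-2,4-dienamide, via enamine 14 (not isolated), via Z-keto aldehyde 15 (not isolated)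
Conditions: pyrrolidine (1.1 equiv), 4 Å MS, CH2Cl2, rt; then 8 (0.8 equiv), CF3CH2OH, −20 °C → rt; then AcOH, NaOAc, THF/H2O, 40 °C
Reagents that add atoms: none
Why: Proposed new method: the exocyclic enamine 14 attacks the terminal alkyne carbon of ynone 8 through its oxygen-bearing β-carbon (Michael addition), the allenolate is protonated by trifluoroethanol on the side away from the new quaternary carbon to give the Z-enone (any E isomer would re-equilibrate through reversible pyrrolidine conjugate addition), and after iminium hydrolysis the amido-methylene C2, the only enolisable position of 15, condenses with the aldehyde to form the C2=C3 enamide bond. The closest known reaction type is the Stork enamine–Robinson annulation of α-branched aldehyde enamines with vinyl ketones to 4,4-disubstituted cyclohexenones, run here with an ethynyl ketone so that the cross-conjugated dienone (p-quinol) level arrives directly, combined with the face-selective alkylation of butane-2,3-diacetal glycerate enolates. The six-membered carbocycle closes by intramolecular aldol condensation, 6-(enolexo)-exo-trig, followed by E1cB loss of water. The single new stereocentre, the spiro carbinol carbon, is controlled by the (5S,6S) diacetal: the chair dioxane carries an axial methoxy group 1,3 to the enamine carbon, so the ynone should enter equatorially on the opposite face, which gives the sense needed for the target. The step needs C- over N-attack and Michael addition over [2+2] cycloaddition with ring opening, secured by the preformed enamine with no free amine and by the protic co-solvent that quenches the zwitterion, and it needs the Z-enone, secured by kinetic protonation and the irreversible cyclodehydration.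

Step 8
Reactants: 16 (2E,4E)-5-cyclohexyl-N-[(2S,3S,6S)-2,3-dimethoxy-2,3-dimethyl-9-oxo-1,4-dioxaspiro[5.5]undeca-7,10-dien-8-yl]penta-2,4-dienamide
Product: 17 (2E,4E)-5-cyclohexyl-N-[(3S)-3-hydroxy-3-(hydroxymethyl)-6-oxocyclohexa-1,4-dien-1-yl]penta-2,4-dienamide
Conditions: TFA/H2O (9:1), 0 °C, 15 min
Reagents that add atoms: none
Why: Aqueous trifluoroacetic acid cleaves the butane-2,3-diacetal through oxocarbenium ions at the acetal carbons, so the C4–O bond and its configuration are untouched, and the p-quinol and the vinylogous imide should tolerate the brief cold exposure.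

Step 9
Reactants: 17 (2E,4E)-5-cyclohexyl-N-[(3S)-3-hydroxy-3-(hydroxymethyl)-6-oxocyclohexa-1,4-dien-1-yl]penta-2,4-dienamide
Product: 18 (2E,4E)-5-cyclohexyl-N-[(3S)-3-hydroxy-6-oxo-3-{[(triethylsilyl)oxy]methyl}cyclohexa-1,4-dien-1-yl]penta-2,4-dienamide
Conditions: Et3SiCl, imidazole, CH2Cl2, −20 °C
Reagents that add atoms: chlorotriethylsilane, CC[Si](Cl)(CC)CC
Why: Silylation with a trialkylsilyl chloride and imidazole is selective for the primary hydroxyl over the tertiary quinol hydroxyl and the amide N–H, and it removes the base-labile free hydroxymethyl group before the basic epoxidation.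

Step 10
Reactants: 18 (2E,4E)-5-cyclohexyl-N-[(3S)-3-hydroxy-6-oxo-3-{[(triethylsilyl)oxy]methyl}cyclohexa-1,4-dien-1-yl]penta-2,4-dienamide
Product: 19 (2E,4E)-5-cyclohexyl-N-[(1R,5S,6S)-5-hydroxy-2-oxo-5-{[(triethylsilyl)oxy]methyl}-7-oxabicyclo[4.1.0]hept-3-en-3-yl]penta-2,4-dienamide
Conditions: tBuOOH (decane), DBU, CH2Cl2, 0 °C
Reagents that add atoms: tert-butyl hydroperoxide, CC(C)(C)OO
Why: Weitz–Scheffer nucleophilic epoxidation, in which tert-butylperoxide adds to C5 of the unsubstituted enone (the C2=C3 alkene is deactivated by the amide nitrogen) on the face of the free tertiary hydroxyl, which hydrogen-bonds the incoming peroxide while the silyloxymethyl group blocks the other face, so the epoxide should form cis to the 4-OH and fix C5 and C6.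

Step 11
Reactants: 19 (2E,4E)-5-cyclohexyl-N-[(1R,5S,6S)-5-hydroxy-2-oxo-5-{[(triethylsilyl)oxy]methyl}-7-oxabicyclo[4.1.0]hept-3-en-3-yl]penta-2,4-dienamide
Product: 20 (2E,4E)-5-cyclohexyl-N-[(1R,5R,6S)-5-formyl-5-hydroxy-2-oxo-7-oxabicyclo[4.1.0]hept-3-en-3-yl]penta-2,4-dienamide
Conditions: (COCl)2, DMSO, CH2Cl2, −78 °C → −30 °C; then Et3N, −78 °C → 0 °C
Reagents that add atoms: none
Why: Under Swern conditions a primary triethylsilyl ether is cleaved by the chlorosulfonium reagent and oxidised in the same pot, while the tertiary hydroxyl cannot be oxidised, so the quaternary α-hydroxy aldehyde (no α-hydrogen to epimerise) should result.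

Step 12
Reactants: 21 dibromomethane; 22 tributyltin chloride
Product: 24 (dibromomethyl)tributylstannane, via dibromomethyllithium 23 (not isolated)
Conditions: LDA, THF/Et2O, −100 °C; then 22, −100 °C → rt
Reagents that add atoms: none
Why: Deprotonation of dibromomethane at very low temperature gives the carbenoid dibromomethyllithium, which is trapped at tin by nucleophilic substitution before α-elimination can occur.

Step 13
Reactants: 20 (2E,4E)-5-cyclohexyl-N-[(1R,5R,6S)-5-formyl-5-hydroxy-2-oxo-7-oxabicyclo[4.1.0]hept-3-en-3-yl]penta-2,4-dienamide; 24 (dibromomethyl)tributylstannane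
Product: 25 (2E,4E)-5-cyclohexyl-N-{(1R,5S,6S)-5-hydroxy-2-oxo-5-[(E)-2-(tributylstannyl)ethenyl]-7-oxabicyclo[4.1.0]hept-3-en-3-yl}penta-2,4-dienamide
Conditions: CrCl2, LiI, THF/DMF, rt, dark
Reagents that add atoms: none
Why: Hodgson variant of the Takai olefination, in which the geminal dichromium species from the dibromide adds selectively to the aldehyde (the ring ketone is far less reactive) and anti-elimination from the β-oxidochromium adduct should give the (E)-alkenylstannane, the neighbouring free hydroxyl being tolerated.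

Step 14
Reactants: 26 glutaconaldehyde potassium salt
Product: 27 (2E,4E)-5-bromopenta-2,4-dienal
Conditions: PPh3, Br2, CH2Cl2, 0 °C → rt
Reagents that add atoms: bromine, BrBr
Why: The enolate oxygen of the glutaconaldehyde anion is activated as an oxyphosphonium salt by Ph3PBr2 and replaced by bromide by addition–elimination, the conjugated (2E,4E)-bromodienal being the thermodynamic product.

Step 15
Reactants: 27 (2E,4E)-5-bromopenta-2,4-dienal
Product: 28 (2E,4E)-5-bromopenta-2,4-dienoic acid
Conditions: NaClO2, NaH2PO4, 2-methylbut-2-ene, tBuOH/H2O, 0 °C → rt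
Reagents that add atoms: sodium chlorite, [Na+].[O-]Cl=O
Why: Pinnick oxidation converts the enal to the acid without touching the alkenyl bromide or the diene, the alkene scavenger removing hypochlorous acid.

Step 16
Reactants: 29 cyclopentane-1,3-dione
Product: 30 2-(hydroxyimino)cyclopentane-1,3-dione
Conditions: NaNO2, aq HCl, 0 °C
Reagents that add atoms: sodium nitrite, [Na+].[O-]N=O
Why: Nitrosation of the highly enolised 1,3-dione at C2 followed by tautomerisation gives the 2-oxime, the standard entry to 2-amino-1,3-diones.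

Step 17
Reactants: 30 2-(hydroxyimino)cyclopentane-1,3-dione
Product: 31 2-amino-3-hydroxycyclopent-2-en-1-one hydrochloride
Conditions: H2 (1 atm), Pd/C, HCl, MeOH, rt
Reagents that add atoms: hydrogen chloride, Cl
Why: Catalytic hydrogenation of the oxime in acidic methanol gives the amine, kept as its hydrochloride in the enol form so that the aminodione cannot self-condense.

Step 18
Reactants: 28 (2E,4E)-5-bromopenta-2,4-dienoic acid; 31 2-amino-3-hydroxycyclopent-2-en-1-one hydrochloride
Product: 33 (2E,4E)-5-bromo-N-(2-hydroxy-5-oxocyclopent-1-en-1-yl)penta-2,4-dienamide, via acid chloride 32 (not isolated)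
Conditions: (COCl)2, cat. DMF, CH2Cl2, 0 °C; then 31, pyridine, THF, 0 °C → rt
Reagents that add atoms: none
Why: Acyl chloride formation and N-acylation of the weakly nucleophilic enaminone-type amine in the presence of pyridine should give the amide, any O-acyl isomer rearranging to the more stable N-acyl vinylogous acid.

Step 19
Reactants: 25 (2E,4E)-5-cyclohexyl-N-{(1R,5S,6S)-5-hydroxy-2-oxo-5-[(E)-2-(tributylstannyl)ethenyl]-7-oxabicyclo[4.1.0]hept-3-en-3-yl}penta-2,4-dienamide; 33 (2E,4E)-5-bromo-N-(2-hydroxy-5-oxocyclopent-1-en-1-yl)penta-2,4-dienamide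
Product: 34 (2E,4E)-5-cyclohexyl-N-[(1R,5R,6S)-5-hydroxy-5-{(1E,3E,5E)-7-[(2-hydroxy-5-oxocyclopent-1-en-1-yl)amino]-7-oxohepta-1,3,5-trien-1-yl}-2-oxo-7-oxabicyclo[4.1.0]hept-3-en-3-yl]penta-2,4-dienamide
Conditions: PdCl2(MeCN)2 (10 mol %), DMF, rt, dark
Reagents that add atoms: none
Why: Stille cross-coupling of an (E)-alkenylstannane with an (E,E)-dienyl bromide proceeds with retention at both partners under neutral, base-free conditions (the divalent palladium precatalyst is reduced in situ to zerovalent palladium), which the epoxy ketone, the free tertiary alcohol and the acidic hydroxycyclopentenone should tolerate, giving the all-E triene.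

**Compound list**

1 | cyclohexanecarbaldehyde | O=CC1CCCCC1 | starting material
2 | triethyl 4-phosphonocrotonate | CCOC(=O)/C=C/CP(=O)(OCC)OCC | starting material
3 | ethyl (2E,4E)-5-cyclohexylpenta-2,4-dienoate | CCOC(=O)/C=C/C=C/C1CCCCC1 | intermediate
4 | (2E,4E)-5-cyclohexylpenta-2,4-dienoic acid | OC(=O)/C=C/C=C/C1CCCCC1 | intermediate
5 | 2-amino-N-methoxy-N-methylacetamide hydrochloride | Cl.NCC(=O)N(C)OC | starting material
6 | (2E,4E)-5-cyclohexyl-N-{2-[methoxy(methyl)amino]-2-oxoethyl}penta-2,4-dienamide | CON(C)C(=O)CNC(=O)/C=C/C=C/C1CCCCC1 | intermediate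
7 | ethynylmagnesium bromide | C#C[Mg]Br | starting material
8 | (2E,4E)-5-cyclohexyl-N-(2-oxobut-3-yn-1-yl)penta-2,4-dienamide | C#CC(=O)CNC(=O)/C=C/C=C/C1CCCCC1 | intermediate
9 | methyl (4S)-2,2-dimethyl-1,3-dioxolane-4-carboxylate | COC(=O)[C@@H]1COC(C)(C)O1 | starting material
10 | butane-2,3-dione | CC(=O)C(C)=O | starting material
11 | trimethyl orthoformate | COC(OC)OC | starting material
12 | methyl (2S,5S,6S)-5,6-dimethoxy-5,6-dimethyl-1,4-dioxane-2-carboxylate (ester equatorial, both OMe axial) | COC(=O)[C@@H]1CO[C@](C)(OC)[C@@](C)(OC)O1 | intermediate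
13 | (2S,5S,6S)-5,6-dimethoxy-5,6-dimethyl-1,4-dioxane-2-carbaldehyde | O=C[C@@H]1CO[C@](C)(OC)[C@@](C)(OC)O1 | intermediate
14 | 1-{[(5S,6S)-5,6-dimethoxy-5,6-dimethyl-1,4-dioxan-2-ylidene]methyl}pyrrolidine (E/Z mixture) | C(=C1CO[C@](C)(OC)[C@@](C)(OC)O1)N1CCCC1 | intermediate
15 | (2R,5S,6S)-2-[(1Z)-4-{[(2E,4E)-5-cyclohexylpenta-2,4-dienoyl]amino}-3-oxobut-1-en-1-yl]-5,6-dimethoxy-5,6-dimethyl-1,4-dioxane-2-carbaldehyde | O=C[C@@]1(/C=C\C(=O)CNC(=O)/C=C/C=C/C2CCCCC2)CO[C@](C)(OC)[C@@](C)(OC)O1 | intermediate
16 | (2E,4E)-5-cyclohexyl-N-[(2S,3S,6S)-2,3-dimethoxy-2,3-dimethyl-9-oxo-1,4-dioxaspiro[5.5]undeca-7,10-dien-8-yl]penta-2,4-dienamide | O=C(/C=C/C=C/C1CCCCC1)NC1=C[C@]3(CO[C@](C)(OC)[C@@](C)(OC)O3)C=CC1=O | intermediate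
17 | (2E,4E)-5-cyclohexyl-N-[(3S)-3-hydroxy-3-(hydroxymethyl)-6-oxocyclohexa-1,4-dien-1-yl]penta-2,4-dienamide | O=C(/C=C/C=C/C1CCCCC1)NC1=C[C@](O)(CO)C=CC1=O | intermediate
18 | (2E,4E)-5-cyclohexyl-N-[(3S)-3-hydroxy-6-oxo-3-{[(triethylsilyl)oxy]methyl}cyclohexa-1,4-dien-1-yl]penta-2,4-dienamide | O=C(/C=C/C=C/C1CCCCC1)NC1=C[C@](O)(CO[Si](CC)(CC)CC)C=CC1=O | intermediate
19 | (2E,4E)-5-cyclohexyl-N-[(1R,5S,6S)-5-hydroxy-2-oxo-5-{[(triethylsilyl)oxy]methyl}-7-oxabicyclo[4.1.0]hept-3-en-3-yl]penta-2,4-dienamide (5-OH cis to the epoxide oxygen) | O=C(/C=C/C=C/C1CCCCC1)NC1=C[C@](O)(CO[Si](CC)(CC)CC)[C@H]2O[C@H]2C1=O | intermediate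
20 | (2E,4E)-5-cyclohexyl-N-[(1R,5R,6S)-5-formyl-5-hydroxy-2-oxo-7-oxabicyclo[4.1.0]hept-3-en-3-yl]penta-2,4-dienamide | O=C(/C=C/C=C/C1CCCCC1)NC1=C[C@](O)(C=O)[C@H]2O[C@H]2C1=O | intermediate
21 | dibromomethane | BrCBr | starting material
22 | tributyltin chloride | CCCC[Sn](Cl)(CCCC)CCCC | starting material
23 | dibromomethyllithium | [Li]C(Br)Br | intermediate
24 | (dibromomethyl)tributylstannane | CCCC[Sn](CCCC)(CCCC)C(Br)Br | intermediate
25 | (2E,4E)-5-cyclohexyl-N-{(1R,5S,6S)-5-hydroxy-2-oxo-5-[(E)-2-(tributylstannyl)ethenyl]-7-oxabicyclo[4.1.0]hept-3-en-3-yl}penta-2,4-dienamide | O=C(/C=C/C=C/C1CCCCC1)NC1=C[C@](O)(/C=C/[Sn](CCCC)(CCCC)CCCC)[C@H]2O[C@H]2C1=O | intermediate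
26 | glutaconaldehyde potassium salt; potassium (1E,3E)-5-oxopenta-1,3-dien-1-olate | [K+].[O-]/C=C/C=C/C=O | starting material
27 | (2E,4E)-5-bromopenta-2,4-dienal | O=C/C=C/C=C/Br | intermediate
28 | (2E,4E)-5-bromopenta-2,4-dienoic acid | OC(=O)/C=C/C=C/Br | intermediate
29 | cyclopentane-1,3-dione | O=C1CCC(=O)C1 | starting material
30 | 2-(hydroxyimino)cyclopentane-1,3-dione | O=C1CCC(=O)C1=NO | intermediate
31 | 2-amino-3-hydroxycyclopent-2-en-1-one hydrochloride | Cl.NC1=C(O)CCC1=O | intermediate
32 | (2E,4E)-5-bromopenta-2,4-dienoyl chloride | ClC(=O)/C=C/C=C/Br | intermediate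
33 | (2E,4E)-5-bromo-N-(2-hydroxy-5-oxocyclopent-1-en-1-yl)penta-2,4-dienamide | O=C(/C=C/C=C/Br)NC1=C(O)CCC1=O | intermediate
34 | (2E,4E)-5-cyclohexyl-N-[(1R,5R,6S)-5-hydroxy-5-{(1E,3E,5E)-7-[(2-hydroxy-5-oxocyclopent-1-en-1-yl)amino]-7-oxohepta-1,3,5-trien-1-yl}-2-oxo-7-oxabicyclo[4.1.0]hept-3-en-3-yl]penta-2,4-dienamide | O=C(/C=C/C=C/C1CCCCC1)NC1=C[C@](O)(/C=C/C=C/C=C/C(=O)NC2=C(O)CCC2=O)[C@H]2O[C@H]2C1=O | target

**Count and risks**

Total step count: 19. Longest linear sequence: 11 steps (steps 1, 2, 3, 4, 7, 8, 9, 10, 11, 13, 19).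

Steps most likely to fail:

1. Step 7 (Proposed new method). What may go wrong: [2+2] cycloaddition of the enamine with the ynone followed by cyclobutene ring opening instead of Michael addition; conjugate addition of amine nitrogen to the ynone; build-up of an E-enone that cannot cyclise; weak facial discrimination on the enamine; oligomerisation of the ynone. Fallback (known chemistry, the ring taken from an arene): setting out from acid 4, oxalyl chloride with catalytic DMF would give (2E,4E)-5-cyclohexylpenta-2,4-dienoyl chloride F1, which acylates commercial 2,5-dimethoxyaniline (pyridine, CH2Cl2) to (2E,4E)-5-cyclohexyl-N-(2,5-dimethoxyphenyl)penta-2,4-dienamide F2. PhI(OAc)2 in MeOH should oxidise this to the quinone monoketal (2E,4E)-5-cyclohexyl-N-(6,6-dimethoxy-3-oxocyclohexa-1,4-dien-1-yl)penta-2,4-dienamide F3. Phase-transfer Weitz–Scheffer epoxidation of its unsubstituted enone double bond (tBuOOH, aq NaOH, toluene, an N-benzyl cinchona-alkaloid ammonium chloride, the pseudoenantiomer being picked for the required sense) would give the epoxy monoketal F4. (E)-2-(tributylstannyl)ethenyllithium F5 (from (E)-1,2-bis(tributylstannyl)ethene and n-BuLi, THF, −78 °C, 2 equiv) should add to the ketone anti to the epoxide to give the carbinol ketal F6. Montmorillonite K10 in CH2Cl2 then unmasks the ring ketone, and the sequence comes back to the route at vinylstannane 25.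

2. Step 10. What may go wrong: insufficient discrimination between the hydroxyl face and the silyloxymethyl face; base-induced degradation of the quinol; loss of the silyl group. Fallback (hydroxyl direction replaced by the bias of the rigid spiro-diacetal, and the order of events changed): setting out from 16, the same peroxide epoxidation is run before the diacetal is removed, where attack syn to the C4–O bond and anti to the ring CH2 is expected, to give the epoxy spiro-diacetal F7. TFA/H2O would then give the epoxy diol (2E,4E)-5-cyclohexyl-N-[5-hydroxy-5-(hydroxymethyl)-2-oxo-7-oxabicyclo[4.1.0]hept-3-en-3-yl]penta-2,4-dienamide F8, and Et3SiCl/imidazole brings the sequence back to the route at 19.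

3. Step 13. What may go wrong: reduction of the α,β-epoxy ketone by divalent chromium; α-ketol rearrangement of aldehyde 20; protodestannylation on work-up. Fallback (no chromium, alkyne instead of direct olefination): setting out from 20, Seyferth–Gilbert homologation with the Ohira–Bestmann reagent (dimethyl (1-diazo-2-oxopropyl)phosphonate, K2CO3, MeOH, 0 °C) would give the terminal alkyne (2E,4E)-5-cyclohexyl-N-[5-ethynyl-5-hydroxy-2-oxo-7-oxabicyclo[4.1.0]hept-3-en-3-yl]penta-2,4-dienamide F9. Hydrostannylation (Bu3SnH, PdCl2(PPh3)2 cat., THF, 0 °C), directed to the terminal carbon by the bulky tertiary carbinol, should give the (E)-alkenylstannane and come back to the route at 25.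

**Further compounds**

F1 | step 7 | (2E,4E)-5-cyclohexylpenta-2,4-dienoyl chloride | ClC(=O)/C=C/C=C/C1CCCCC1
F2 | step 7 | (2E,4E)-5-cyclohexyl-N-(2,5-dimethoxyphenyl)penta-2,4-dienamide | COc1ccc(OC)c(NC(=O)/C=C/C=C/C2CCCCC2)c1
F3 | step 7 | (2E,4E)-5-cyclohexyl-N-(6,6-dimethoxy-3-oxocyclohexa-1,4-dien-1-yl)penta-2,4-dienamide | O=C(/C=C/C=C/C1CCCCC1)NC1=CC(=O)C=CC1(OC)OC
F4 | step 7 | (2E,4E)-5-cyclohexyl-N-(5,5-dimethoxy-2-oxo-7-oxabicyclo[4.1.0]hept-3-en-4-yl)penta-2,4-dienamide, epoxide on the face required for 25 | O=C(/C=C/C=C/C1CCCCC1)NC1=CC(=O)[C@H]2O[C@H]2C1(OC)OC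
F5 | step 7 | (E)-2-(tributylstannyl)ethenyllithium | [Li]/C=C/[Sn](CCCC)(CCCC)CCCC
F6 | step 7 | (2E,4E)-5-cyclohexyl-N-{5-hydroxy-2,2-dimethoxy-5-[(E)-2-(tributylstannyl)ethenyl]-7-oxabicyclo[4.1.0]hept-3-en-3-yl}penta-2,4-dienamide, hydroxyl cis to the epoxide oxygen | O=C(/C=C/C=C/C1CCCCC1)NC1=C[C@](O)(/C=C/[Sn](CCCC)(CCCC)CCCC)[C@H]2O[C@H]2C1(OC)OC
F7 | step 10 | epoxide of 16 at the unsubstituted enone double bond, epoxide oxygen cis to the spiro C–O bond | O=C(/C=C/C=C/C1CCCCC1)NC1=C[C@]3(CO[C@](C)(OC)[C@@](C)(OC)O3)[C@H]2O[C@H]2C1=O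
F8 | step 10 | (2E,4E)-5-cyclohexyl-N-[5-hydroxy-5-(hydroxymethyl)-2-oxo-7-oxabicyclo[4.1.0]hept-3-en-3-yl]penta-2,4-dienamide, hydroxyl cis to the epoxide oxygen | O=C(/C=C/C=C/C1CCCCC1)NC1=C[C@](O)(CO)[C@H]2O[C@H]2C1=O
F9 | step 13 | (2E,4E)-5-cyclohexyl-N-[5-ethynyl-5-hydroxy-2-oxo-7-oxabicyclo[4.1.0]hept-3-en-3-yl]penta-2,4-dienamide, hydroxyl cis to the epoxide oxygen | O=C(/C=C/C=C/C1CCCCC1)NC1=C[C@](O)(C#C)[C@H]2O[C@H]2C1=O
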